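## Structural features

The target is a spiro[5.5]undecane in which two cyclohexanes share one quaternary carbon, C6. Ring A holds C1 (methylidene carbon), C2 (carbinol), C3, C4 (CHBr) and C5 (C(CH3)2). Ring B holds C7, C8 (CHBr), C9 (C(CH3)Cl), C10 and C11. In ring A the allylic alcohol sits beside the exocyclic alkene, the C4 bromide is trans to the C2 hydroxyl across C3, and C5 is bonded directly to C6, so two quaternary carbons are neighbours. In ring B the C9 chloride and the C8 bromide are trans and the C9 methyl is cis to the bromide. In the chair that keeps C5 equatorial on ring B both halogens are equatorial and the methyl is axial. C6 is a stereocentre only because C8 and C10 differ, so its configuration is decided by which arm of ring B carries the bromide. Fragile points are the tertiary chloride (ionisation, elimination), the allylic alcohol next to the alkene (ionisation, transposition) and the secondary bromides towards base. The C4 bromide is neopentylic: robust once made, but not accessible by displacement. The real difficulties are the vicinal quaternary pair C5–C6, a neopentyl bromide of defined configuration, and an equatorial C8 bromide lying syn to C5, which diaxial addition to a ring B alkene would not deliver. The key step uses the C1(=CH2)–C2(O) unit of ring A, the signature of a reductive alkyne–aldehyde coupling: C1 is the internal carbon of an alkyne on C6 and C2 is an aldehyde carbon.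

## Logic of the disconnections

30 ⇒ 29. The O–Si bond is cut. The allylic alcohol is kept masked until the end because the conditions that install the tertiary chloride would also attack a free allylic hydroxyl. The forward step needs a fluoride source that is not basic enough to eliminate the halides.

29 ⇒ 27 ⇒ 26. The C9–Cl bond and then the C9–CH3 bond are cut, leading back to a ketone at C9. The ketone both accepts the methyl group and activates C8. Two substituents and one stereocentre disappear. The forward steps must deliver methyl axially (cis to the C8 bromide) and replace the tertiary hydroxyl by chloride with retention.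

26 ⇒ 24 ⇒ 23. The C8–Br bond is cut and the enol ether that marks C8 is returned to the ketone. Ring B becomes symmetric, so C6 and C8 both cease to be stereocentres. The forward demand is high: a chiral base must choose one of two diastereotopic methylene groups, and the bromide must end equatorial.

23 ⇒ 22 ⇒ 20. The ketal is restored and the C4–Br bond is exchanged for a C4–B bond of opposite configuration. A neopentyl bromide cannot be made by substitution at carbon, and a boronate passes through the nickel step where a bromide would not. The forward step must be a halodeboronation with clean inversion.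

20 ⇒ 18 + 19. The C1–C2 bond is cut, which opens ring A to an alkyne on C6 and an aldehyde at the end of a four-carbon tether. One ring and the C2 stereocentre are removed. The forward step must close exo and place oxygen cis to boron.

18 ⇒ 17 ⇒ 16 ⇒ 14 + 15. The aldehyde is traced to an ester, the alkyne C–H to a C–Si bond, and the C–B bond is cut to an E-enoate and the diboron reagent. This removes the only stereocentre of the open chain. The forward step needs face-selective boryl addition at a very hindered β-carbon, and the alkyne must be capped while boryl–copper species are present.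

14 ⇒ 12 + 13 and 12 ⇒ 11. The enoate C=C bond is cut by olefination logic, and the aldehyde is traced to a vinyl group. The forward cleavage must take the alkene and spare the capped alkyne.

11 ⇒ 9 ⇒ 8 ⇒ 7 ⇒ 6. The alkyne is traced through the dibromoalkene to the aldehyde, the primary alcohol and the carboxylic acid. Only oxidation-level changes and a one-carbon homologation at a carbon without α-hydrogen are needed.

6 ⇒ 3 ⇒ 1 + 2. The C5–C6 bond is cut by a [3,3] transform, then the ester C–O bond. The most congested bond of the skeleton is thereby formed intramolecularly and both quaternary carbons appear in one step, from two commercial compounds. The forward rearrangement needs heat.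

## Other disconnections considered

Alternative 1: The cut is the C5–C6 bond, between the gem-dimethyl carbon and the spiro carbon. Forward, the tertiary hydroxyl of bromohydrin A1 is ionised, the neighbouring bromine bridges, and the ring carbon of the tetrasubstituted exocyclic alkene attacks the dimethyl-bearing carbon; loss of a methyl proton gives bromo spiro diene A2.
- In favour: both quaternary carbons, ring A, the C4 bromide and the methylidene arise in one step. The C4 bromide is made directly, without boron, and C6 follows from the E geometry through a chair transition state instead of a chiral base. On these two points, and on step count up to A2, the alternative is the better one.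
- Against: the cation has other exits (endocyclic proton loss, capture by the ring alkene). A1 must be a single enantiomer with a defined tetrasubstituted alkene. A2 still lacks three substituents. The C2 hydroxyl would need a late allylic oxidation trans to the C4 bromide in the presence of a second alkene. Bromochlorination of the ring B alkene of A2 is expected to open diaxially in the chair that keeps C5 equatorial, which puts bromine anti to C5, the opposite of the target.
- Comparison: structurally A2 carries less than 20, which already has the C2 oxygen and the C4 heteroatom in the right relative configuration. Mechanistically a cationic cascade with competing pathways stands against a neutral cyclisation whose regiochemistry is fixed by the tether. The alternative wins on length, the chosen plan on control of C2, C8 and C9.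

Alternative 2: The cut is the C1–C6 bond. Forward, zerovalent palladium inserts into the vinyl bromide of A3, 6-exo carbopalladation of the tethered cyclohexene follows, and β-hydride elimination gives spiro diene ketal A4.
- In favour: the spiro centre and the methylidene are made together. The alkene left in ring B marks C7/C8, so C6 is decided in the ring closure and no desymmetrisation is needed; here the alternative equals or betters the chosen plan. Both ring A stereocentres are already in A3.
- Against: the new bond joins a vinyl carbon to a fully substituted alkene carbon next to C5, so the vicinal quaternary pair is created in a congested insertion. The face of the cyclohexene, and with it C6, is controlled only by the remote C2 and C4 centres. A3 needs the anti silyloxy/bromide array with the neopentyl bromide on an open chain, which moves the hardest substitution problem instead of removing it.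
- Comparison: structurally A4 and 20 are at a similar level. Both key steps are metal-mediated cyclisations, but the chosen one joins an sp carbon to an aldehyde carbon while the Heck closure has to form a quaternary centre. Step counts are comparable: the alternative saves the boron-to-bromine exchange and the chiral base step and pays for them in the synthesis of A3.

Alternative 3: The cuts are the C6–C11 and C7–C8 bonds, so ring B is annulated onto ring A. Forward, the dienolate of bromo aldehyde A5 adds through its α-carbon to methyl vinyl ketone A6, and aldol condensation of the methyl ketone onto the formyl group gives bromo spiro cyclohexenone A7.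
- In favour: convergent and short. The methylidene arises automatically by deconjugative α-alkylation, and the enone distinguishes the two arms of ring B so that C6 is set in the annulation. In step economy it is better than the chosen plan.
- Against: enolate chemistry is run with a bromide three atoms from the nucleophilic carbon (cyclopropane formation, elimination). The relay from C4 to C6 across C5 is a 1,3 induction of uncertain size. A5 needs an enantioselective bromocyclisation of its own. A7 lacks the C2 oxygen, and the enone must still be turned into the C8 bromo ketone.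
- Comparison: structurally A7 is ahead in ring B and behind in ring A. Mechanistically polar enolate steps stand against a nickel cyclisation. The alternative is shorter; the chosen plan sets C2 in the ring-forming step and exposes only the neopentyl C4 bromide to strong base.

Key step: step 12

Assumption: the sense of induction of the ferrocenyl bisphosphine (step 9) and of the lithium amide (step 15) is taken from the simplest models (β-alkyl enoates; 4-tert-butylcyclohexanone, with C5 in the role of the equatorial tert-butyl group); if either is reversed on these substrates the mirror-image ligand or base is used with no other change.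

Remark: all spiro compounds keep the atom numbering of the target.

## Route

Step 1
Reactants: 1 1,4-dioxaspiro[4.5]decane-8-carboxylic acid; 2 prenol (3-methylbut-2-en-1-ol)
Product: 3 prenyl 1,4-dioxaspiro[4.5]decane-8-carboxylate
Conditions: EDC·HCl, 4-(dimethylamino)pyridine, CH2Cl2, 23 °C
Reagents that add atoms: none
Why: Carbodiimide (Steglich-type) esterification of an unhindered acid with a primary allylic alcohol; the neutral conditions leave the ketal untouched.

Step 2
Reactants: 3 prenyl 1,4-dioxaspiro[4.5]decane-8-carboxylate
Product: 6 8-(2-methylbut-3-en-2-yl)-1,4-dioxaspiro[4.5]decane-8-carboxylic acid, via silyl ketene acetal 4 (not isolated), via trimethylsilyl ester 5 (not isolated)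
Conditions: LiN(i-Pr)2, Me3SiCl, THF, −78 °C; then toluene, 100 °C; aqueous citric acid
Reagents that add atoms: none
Why: Ireland–Claisen rearrangement: the tetrasubstituted ketene acetal 4 (no geometry issue, the ring is symmetric) shifts [3,3] onto the dimethyl-substituted allyl terminus, so the C5–C6 bond and both quaternary carbons form in one concerted intramolecular step; no stereocentre is created.

Step 3
Reactants: 6 8-(2-methylbut-3-en-2-yl)-1,4-dioxaspiro[4.5]decane-8-carboxylic acid
Product: 7 [8-(2-methylbut-3-en-2-yl)-1,4-dioxaspiro[4.5]decan-8-yl]methanol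
Conditions: LiAlH4, THF, 0 → 65 °C
Reagents that add atoms: none
Why: Hydride reduction of a hindered carboxylic acid to the primary alcohol; the alkene and the ketal are inert to LiAlH4.

Step 4
Reactants: 7 [8-(2-methylbut-3-en-2-yl)-1,4-dioxaspiro[4.5]decan-8-yl]methanol
Product: 8 8-(2-methylbut-3-en-2-yl)-1,4-dioxaspiro[4.5]decane-8-carbaldehyde
Conditions: Dess–Martin periodinane, pyridine, CH2Cl2, 23 °C
Reagents that add atoms: none
Why: Dess–Martin oxidation; the aldehyde has no α-hydrogen, so enolisation-derived side reactions are excluded, and pyridine buffers the acetic acid for the ketal.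

Step 5
Reactants: 8 8-(2-methylbut-3-en-2-yl)-1,4-dioxaspiro[4.5]decane-8-carbaldehyde
Product: 9 8-(2,2-dibromoethenyl)-8-(2-methylbut-3-en-2-yl)-1,4-dioxaspiro[4.5]decane
Conditions: CBr4, PPh3, Et3N, CH2Cl2, 0 °C
Reagents that add atoms: carbon tetrabromide, BrC(Br)(Br)Br
Why: First stage of the Corey–Fuchs alkyne synthesis (Wittig-type dibromomethylenation); the small ylide should reach the hindered, non-enolisable aldehyde.

Step 6
Reactants: 9 8-(2,2-dibromoethenyl)-8-(2-methylbut-3-en-2-yl)-1,4-dioxaspiro[4.5]decane
Product: 11 triisopropyl{[8-(2-methylbut-3-en-2-yl)-1,4-dioxaspiro[4.5]decan-8-yl]ethynyl}silane, via lithium acetylide 10 (not isolated)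
Conditions: n-BuLi (2.2 equiv), THF, −78 → 0 °C; then i-Pr3SiOTf, −78 → 23 °C
Reagents that add atoms: triisopropylsilyl trifluoromethanesulfonate, CC(C)[Si](OS(=O)(=O)C(F)(F)F)(C(C)C)C(C)C
Why: Second stage of Corey–Fuchs: bromine–lithium exchange, α-elimination and 1,2-shift give the alkyne, and the second equivalent of base forms acetylide 10, which is silylated at its unhindered terminus; the cap is needed because a free terminal alkyne would itself be borylated by the copper–boryl species of step 9.

Step 7
Reactants: 11 triisopropyl{[8-(2-methylbut-3-en-2-yl)-1,4-dioxaspiro[4.5]decan-8-yl]ethynyl}silane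
Product: 12 2-methyl-2-{8-[(triisopropylsilyl)ethynyl]-1,4-dioxaspiro[4.5]decan-8-yl}propanal
Conditions: O3, CH2Cl2/MeOH, −78 °C (Sudan red 7B end point); then PPh3
Reagents that add atoms: ozone, [O-][O+]=O
Why: Ozonolysis with reductive work-up; a monosubstituted alkene reacts with ozone far faster than a silyl-capped alkyne, and the dye end point guards against over-oxidation.

Step 8
Reactants: 12 2-methyl-2-{8-[(triisopropylsilyl)ethynyl]-1,4-dioxaspiro[4.5]decan-8-yl}propanal; 13 trimethyl phosphonoacetate
Product: 14 methyl (E)-4-methyl-4-{8-[(triisopropylsilyl)ethynyl]-1,4-dioxaspiro[4.5]decan-8-yl}pent-2-enoate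
Conditions: NaH, THF, 0 → 23 °C
Reagents that add atoms: none
Why: Horner–Wadsworth–Emmons olefination of a non-enolisable α-quaternary aldehyde; the stabilised phosphonate anion gives the E-enoate.

Step 9
Reactants: 14 methyl (E)-4-methyl-4-{8-[(triisopropylsilyl)ethynyl]-1,4-dioxaspiro[4.5]decan-8-yl}pent-2-enoate; 15 bis(pinacolato)diboron
Product: 16 methyl (3S)-4-methyl-3-(pinacolatoboryl)-4-{8-[(triisopropylsilyl)ethynyl]-1,4-dioxaspiro[4.5]decan-8-yl}pentanoate
Conditions: CuCl (cat.), NaOt-Bu (cat.), (R)-1-[(S)-2-(diphenylphosphino)ferrocenyl]ethyldicyclohexylphosphine (cat.), MeOH (2 equiv), THF, 23 °C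
Reagents that add atoms: none
Why: Copper-catalysed asymmetric conjugate borylation (boryl–copper addition to the enoate, then protonation of the copper enolate by methanol); the chiral bisphosphine selects the alkene face and sets the C–B stereocentre as S, and the capped, doubly neopentyl alkyne is too hindered to compete.

Step 10
Reactants: 16 methyl (3S)-4-methyl-3-(pinacolatoboryl)-4-{8-[(triisopropylsilyl)ethynyl]-1,4-dioxaspiro[4.5]decan-8-yl}pentanoate
Product: 17 methyl (3S)-4-(8-ethynyl-1,4-dioxaspiro[4.5]decan-8-yl)-4-methyl-3-(pinacolatoboryl)pentanoate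
Conditions: Bu4NF, THF, 0 °C
Reagents that add atoms: none
Why: Fluoride cleavage of the C(sp)–Si bond; the pinacol boronate and the methyl ester tolerate Bu4NF at 0 °C, and it is done before the aldehyde is unveiled to avoid base-induced aldol chemistry.

Step 11
Reactants: 17 methyl (3S)-4-(8-ethynyl-1,4-dioxaspiro[4.5]decan-8-yl)-4-methyl-3-(pinacolatoboryl)pentanoate
Product: 18 (3S)-4-(8-ethynyl-1,4-dioxaspiro[4.5]decan-8-yl)-4-methyl-3-(pinacolatoboryl)pentanal
Conditions: i-Bu2AlH, CH2Cl2, −78 °C; aqueous potassium sodium tartrate
Reagents that add atoms: none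
Why: Partial reduction of the methyl ester through the stable aluminium hemiacetal at −78 °C; a β-boryl aldehyde has no leaving group to eliminate, and the C–B stereocentre is not involved.

Step 12
Reactants: 18 (3S)-4-(8-ethynyl-1,4-dioxaspiro[4.5]decan-8-yl)-4-methyl-3-(pinacolatoboryl)pentanal; 19 triisopropylsilane
Product: 20 (2R,4S)-5,5-dimethyl-1-methylidene-4-(pinacolatoboryl)-2-(triisopropylsilyloxy)spiro[5.5]undecan-9-one ethylene ketal
Conditions: bis(1,5-cyclooctadiene)nickel Ni(cod)2 (15 mol %), 1,3-dimesitylimidazol-2-ylidene (15 mol %), i-Pr3SiH (3 equiv), THF, 23 °C, slow addition of 18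
Reagents that add atoms: none
Why: Zerovalent nickel binds the alkyne and the aldehyde and cyclises oxidatively to an oxanickelacyclopentene, which forms the C1–C2 bond; σ-bond metathesis of Ni–O with Si–H and C–H reductive elimination then release the silyl ether and the catalyst. The closest known reaction type is the nickel-catalysed reductive cyclisation of ynals with trialkylsilanes. Ring A closes 6-exo-dig: only the internal alkyne carbon enters the ring, the terminal carbon becomes the methylidene, and an endo closure is geometrically excluded for a six-membered ring. The new C2 stereocentre is controlled by the boron-bearing carbon: in the chair-like tether the bulky boronate next to C5 stays equatorial and the carbonyl oxygen must lie in the plane of the metallacycle, hence pseudo-equatorial, so oxygen and boron emerge cis. The step needs chemoselectivity over alkyne oligomerisation and simple hydrosilylation, which the intramolecular setting, the two quaternary carbons that pre-fold the chain (Thorpe–Ingold effect) and slow addition should secure. The substrate contains no carbon–halogen bond for nickel to insert into, and boronate and ketal are inert. Triisopropylsilane is chosen so that the silyl ether survives the later ketal hydrolysis.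

Step 13
Reactants: 20 (2R,4S)-5,5-dimethyl-1-methylidene-4-(pinacolatoboryl)-2-(triisopropylsilyloxy)spiro[5.5]undecan-9-one ethylene ketal
Product: 22 (2R,4R)-4-bromo-5,5-dimethyl-1-methylidene-2-(triisopropylsilyloxy)spiro[5.5]undecan-9-one ethylene ketal, via aryl boronate complex 21 (not isolated)
Conditions: 3,5-(CF3)2C6H3Li (from the aryl bromide and n-BuLi), THF, −78 °C; then NBS, −78 → 0 °C
Reagents that add atoms: N-bromosuccinimide, O=C1CCC(=O)N1Br
Why: Stereoinvertive halodeboronation: the electron-poor aryllithium gives tetracoordinate complex 21, whose C–B bond is attacked by electrophilic bromine from the rear (SE2 with inversion), turning the cis boronate into the bromide trans to the silyloxy group; the electron-poor aryl group disfavours single-electron pathways, and the alkene is far less nucleophilic than the boronate complex.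

Step 14
Reactants: 22 (2R,4R)-4-bromo-5,5-dimethyl-1-methylidene-2-(triisopropylsilyloxy)spiro[5.5]undecan-9-one ethylene ketal
Product: 23 (2R,4R)-4-bromo-5,5-dimethyl-1-methylidene-2-(triisopropylsilyloxy)spiro[5.5]undecan-9-one
Conditions: pyridinium p-toluenesulfonate, acetone/H2O, 60 °C
Reagents that add atoms: water, O
Why: Acid-catalysed ketal hydrolysis; the triisopropylsilyl ether and the neopentyl bromide are stable to this weak acid.

Step 15
Reactants: 23 (2R,4R)-4-bromo-5,5-dimethyl-1-methylidene-2-(triisopropylsilyloxy)spiro[5.5]undecan-9-one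
Product: 24 (2R,4R,6S)-4-bromo-5,5-dimethyl-1-methylidene-2-(triisopropylsilyloxy)-9-(trimethylsilyloxy)spiro[5.5]undec-8-ene
Conditions: LiN[(R)-CH(CH3)Ph]2 (from the amine and n-BuLi), Me3SiCl, THF, −100 → −78 °C
Reagents that add atoms: chlorotrimethylsilane, C[Si](C)(C)Cl
Why: Desymmetrising enolisation by a chiral lithium amide with internal silyl quench: the base removes an axial α-hydrogen from one of the two diastereotopic methylene groups in the chair that keeps C5 equatorial, which decides which arm becomes C8 and so fixes C6; the choice is reagent-controlled, and since the substrate is one enantiomer the minor regioisomer is a separable diastereomer.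

Step 16
Reactants: 24 (2R,4R,6S)-4-bromo-5,5-dimethyl-1-methylidene-2-(triisopropylsilyloxy)-9-(trimethylsilyloxy)spiro[5.5]undec-8-ene
Product: 26 (2R,4R,6S,8S)-4,8-dibromo-5,5-dimethyl-1-methylidene-2-(triisopropylsilyloxy)spiro[5.5]undecan-9-one, via axial bromo ketone 25 (not isolated)
Conditions: NBS, THF, −78 °C; then LiBr, acetone, 23 °C
Reagents that add atoms: N-bromosuccinimide, O=C1CCC(=O)N1Br
Why: Electrophilic α-bromination of the silyl enol ether at C8 (position fixed by the enol ether); stereoelectronic axial attack gives 25, and degenerate SN2 exchange with bromide then inverts C8 to the thermodynamic equatorial bromide 26, which avoids the 1,3-diaxial contact with the axial C1; the neopentyl C4 bromide cannot exchange, and the absence of acid prevents bromine migration to C10.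

Step 17
Reactants: 26 (2R,4R,6S,8S)-4,8-dibromo-5,5-dimethyl-1-methylidene-2-(triisopropylsilyloxy)spiro[5.5]undecan-9-one
Product: 27 (2R,4R,6S,8S,9S)-4,8-dibromo-5,5,9-trimethyl-1-methylidene-2-(triisopropylsilyloxy)spiro[5.5]undecan-9-ol
Conditions: AlMe3 (3 equiv), toluene, −40 → 0 °C
Reagents that add atoms: trimethylaluminium, C[Al](C)C
Why: 1,2-Addition of methyl from excess AlMe3 in a hydrocarbon solvent, conditions known to favour axial delivery to cyclohexanones; methyl ends axial and cis to the equatorial bromide, the hydroxyl equatorial and trans to it, and the non-basic reagent avoids enolisation and epoxide formation.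

Step 18
Reactants: 27 (2R,4R,6S,8S,9S)-4,8-dibromo-5,5,9-trimethyl-1-methylidene-2-(triisopropylsilyloxy)spiro[5.5]undecan-9-ol
Product: 29 (2R,4R,6S,8S,9S)-4,8-dibromo-9-chloro-5,5,9-trimethyl-1-methylidene-2-(triisopropylsilyloxy)spiro[5.5]undecane, via chlorosulfite 28 (not isolated)
Conditions: SOCl2, 2,6-di-tert-butyl-4-methylpyridine, CH2Cl2, −40 → 0 °C
Reagents that add atoms: thionyl chloride, O=S(Cl)Cl
Why: Deoxychlorination through tertiary chlorosulfite 28: ionisation and collapse of the ion pair return chloride to the face that oxygen left (retention), and the opposite face is shielded or bridged by the neighbouring bromine, so both effects give chloride trans to bromine; the hindered base removes HCl to protect the alkene.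

Step 19
Reactants: 29 (2R,4R,6S,8S,9S)-4,8-dibromo-9-chloro-5,5,9-trimethyl-1-methylidene-2-(triisopropylsilyloxy)spiro[5.5]undecane
Product: 30 (2R,4R,6S,8S,9S)-4,8-dibromo-9-chloro-5,5,9-trimethyl-1-methylidenespiro[5.5]undecan-2-ol
Conditions: HF·pyridine, THF/pyridine, 0 → 23 °C
Reagents that add atoms: none
Why: Fluoride cleavage of the silyl ether under weakly acidic, non-basic conditions, so that neither the tertiary chloride nor the secondary bromides eliminate.

## Compound list

1 | 1,4-dioxaspiro[4.5]decane-8-carboxylic acid | OC(=O)C1CCC2(CC1)OCCO2 | starting material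
2 | prenol (3-methylbut-2-en-1-ol) | CC(C)=CCO | starting material
3 | prenyl 1,4-dioxaspiro[4.5]decane-8-carboxylate | CC(C)=CCOC(=O)C1CCC2(CC1)OCCO2 | intermediate
4 | trimethylsilyl prenyl ketene acetal of 3 (not isolated) | CC(C)=CCOC(O[Si](C)(C)C)=C1CCC2(CC1)OCCO2 | intermediate
5 | trimethylsilyl 8-(2-methylbut-3-en-2-yl)-1,4-dioxaspiro[4.5]decane-8-carboxylate (not isolated) | C=CC(C)(C)C1(C(=O)O[Si](C)(C)C)CCC2(CC1)OCCO2 | intermediate
6 | 8-(2-methylbut-3-en-2-yl)-1,4-dioxaspiro[4.5]decane-8-carboxylic acid | C=CC(C)(C)C1(C(=O)O)CCC2(CC1)OCCO2 | intermediate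
7 | [8-(2-methylbut-3-en-2-yl)-1,4-dioxaspiro[4.5]decan-8-yl]methanol | C=CC(C)(C)C1(CO)CCC2(CC1)OCCO2 | intermediate
8 | 8-(2-methylbut-3-en-2-yl)-1,4-dioxaspiro[4.5]decane-8-carbaldehyde | C=CC(C)(C)C1(C=O)CCC2(CC1)OCCO2 | intermediate
9 | 8-(2,2-dibromoethenyl)-8-(2-methylbut-3-en-2-yl)-1,4-dioxaspiro[4.5]decane | C=CC(C)(C)C1(C=C(Br)Br)CCC2(CC1)OCCO2 | intermediate
10 | {[8-(2-methylbut-3-en-2-yl)-1,4-dioxaspiro[4.5]decan-8-yl]ethynyl}lithium (not isolated) | C=CC(C)(C)C1(C#C[Li])CCC2(CC1)OCCO2 | intermediate
11 | triisopropyl{[8-(2-methylbut-3-en-2-yl)-1,4-dioxaspiro[4.5]decan-8-yl]ethynyl}silane | C=CC(C)(C)C1(C#C[Si](C(C)C)(C(C)C)C(C)C)CCC2(CC1)OCCO2 | intermediate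
12 | 2-methyl-2-{8-[(triisopropylsilyl)ethynyl]-1,4-dioxaspiro[4.5]decan-8-yl}propanal | O=CC(C)(C)C1(C#C[Si](C(C)C)(C(C)C)C(C)C)CCC2(CC1)OCCO2 | intermediate
13 | trimethyl phosphonoacetate | COC(=O)CP(=O)(OC)OC | starting material
14 | methyl (E)-4-methyl-4-{8-[(triisopropylsilyl)ethynyl]-1,4-dioxaspiro[4.5]decan-8-yl}pent-2-enoate | COC(=O)/C=C/C(C)(C)C1(C#C[Si](C(C)C)(C(C)C)C(C)C)CCC2(CC1)OCCO2 | intermediate
15 | bis(pinacolato)diboron | CC1(C)OB(OC1(C)C)B1OC(C)(C)C(C)(C)O1 | starting material
16 | methyl (3S)-4-methyl-3-(4,4,5,5-tetramethyl-1,3,2-dioxaborolan-2-yl)-4-{8-[(triisopropylsilyl)ethynyl]-1,4-dioxaspiro[4.5]decan-8-yl}pentanoate | C(#C[Si](C(C)C)(C(C)C)C(C)C)C1(CCC2(CC1)OCCO2)C(C)(C)[C@H](CC(=O)OC)B1OC(C)(C)C(C)(C)O1 | intermediate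
17 | methyl (3S)-4-(8-ethynyl-1,4-dioxaspiro[4.5]decan-8-yl)-4-methyl-3-(4,4,5,5-tetramethyl-1,3,2-dioxaborolan-2-yl)pentanoate | C#CC1(CCC2(CC1)OCCO2)C(C)(C)[C@H](CC(=O)OC)B1OC(C)(C)C(C)(C)O1 | intermediate
18 | (3S)-4-(8-ethynyl-1,4-dioxaspiro[4.5]decan-8-yl)-4-methyl-3-(4,4,5,5-tetramethyl-1,3,2-dioxaborolan-2-yl)pentanal (ynal boronate, key-step precursor) | C#CC1(CCC2(CC1)OCCO2)C(C)(C)[C@H](CC=O)B1OC(C)(C)C(C)(C)O1 | intermediate
19 | triisopropylsilane | CC(C)[SiH](C(C)C)C(C)C | starting material
20 | (2R,4S)-5,5-dimethyl-1-methylidene-4-(4,4,5,5-tetramethyl-1,3,2-dioxaborolan-2-yl)-2-(triisopropylsilyloxy)spiro[5.5]undecan-9-one ethylene ketal (oxygen and boron cis; key-step product) | C=C1[C@H](O[Si](C(C)C)(C(C)C)C(C)C)C[C@H](B3OC(C)(C)C(C)(C)O3)C(C)(C)C12CCC4(CC2)OCCO4 | intermediate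
21 | lithium [3,5-bis(trifluoromethyl)phenyl] boronate complex of 20 (not isolated) | [Li+].C=C1[C@H](O[Si](C(C)C)(C(C)C)C(C)C)C[C@H]([B-]3(c5cc(C(F)(F)F)cc(C(F)(F)F)c5)OC(C)(C)C(C)(C)O3)C(C)(C)C12CCC4(CC2)OCCO4 | intermediate
22 | (2R,4R)-4-bromo-5,5-dimethyl-1-methylidene-2-(triisopropylsilyloxy)spiro[5.5]undecan-9-one ethylene ketal (bromide trans to silyloxy) | C=C1[C@H](O[Si](C(C)C)(C(C)C)C(C)C)C[C@@H](Br)C(C)(C)C12CCC3(CC2)OCCO3 | intermediate
23 | (2R,4R)-4-bromo-5,5-dimethyl-1-methylidene-2-(triisopropylsilyloxy)spiro[5.5]undecan-9-one | C=C1[C@H](O[Si](C(C)C)(C(C)C)C(C)C)C[C@@H](Br)C(C)(C)C12CCC(=O)CC2 | intermediate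
24 | (2R,4R,6S)-4-bromo-5,5-dimethyl-1-methylidene-2-(triisopropylsilyloxy)-9-(trimethylsilyloxy)spiro[5.5]undec-8-ene | C=C1[C@H](O[Si](C(C)C)(C(C)C)C(C)C)C[C@@H](Br)C(C)(C)[C@]12CCC(O[Si](C)(C)C)=CC2 | intermediate
25 | (2R,4R,6S,8R)-4,8-dibromo-5,5-dimethyl-1-methylidene-2-(triisopropylsilyloxy)spiro[5.5]undecan-9-one (axial C8 bromide, not isolated) | C=C1[C@H](O[Si](C(C)C)(C(C)C)C(C)C)C[C@@H](Br)C(C)(C)[C@]12CCC(=O)[C@H](Br)C2 | intermediate
26 | (2R,4R,6S,8S)-4,8-dibromo-5,5-dimethyl-1-methylidene-2-(triisopropylsilyloxy)spiro[5.5]undecan-9-one (equatorial C8 bromide) | C=C1[C@H](O[Si](C(C)C)(C(C)C)C(C)C)C[C@@H](Br)C(C)(C)[C@]12CCC(=O)[C@@H](Br)C2 | intermediate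
27 | (2R,4R,6S,8S,9S)-4,8-dibromo-5,5,9-trimethyl-1-methylidene-2-(triisopropylsilyloxy)spiro[5.5]undecan-9-ol (methyl cis, hydroxyl trans to the C8 bromide) | C=C1[C@H](O[Si](C(C)C)(C(C)C)C(C)C)C[C@@H](Br)C(C)(C)[C@]12CC[C@](C)(O)[C@@H](Br)C2 | intermediate
28 | chlorosulfite of 27 (not isolated) | C=C1[C@H](O[Si](C(C)C)(C(C)C)C(C)C)C[C@@H](Br)C(C)(C)[C@]12CC[C@](C)(OS(Cl)=O)[C@@H](Br)C2 | intermediate
29 | (2R,4R,6S,8S,9S)-4,8-dibromo-9-chloro-5,5,9-trimethyl-1-methylidene-2-(triisopropylsilyloxy)spiro[5.5]undecane | C=C1[C@H](O[Si](C(C)C)(C(C)C)C(C)C)C[C@@H](Br)C(C)(C)[C@]12CC[C@](C)(Cl)[C@@H](Br)C2 | intermediate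
30 | (2R,4R,6S,8S,9S)-4,8-dibromo-9-chloro-5,5,9-trimethyl-1-methylidenespiro[5.5]undecan-2-ol | C=C1[C@H](O)C[C@@H](Br)C(C)(C)[C@]12CC[C@](C)(Cl)[C@@H](Br)C2 | target

## Step count and least certain steps

Total: 19 steps. Longest linear sequence: 19 steps (1 → 30); compounds 2, 13, 15 and 19 are commercial.

Step 12 (key step). The most likely failures are oligomerisation or direct hydrosilylation of the terminal alkyne in place of oxidative cyclisation at the congested internal alkyne carbon, and loss of cis selectivity through a boat-like metallacycle. Fallback: the same bond is made by a chromium-mediated vinyl addition. It sets out from 17: Markovnikov hydroiodination of the alkyne (9-iodo-9-borabicyclo[3.3.1]nonane, then acetic acid) would give the vinyl iodide ester F1; reduction with i-Bu2AlH at −78 °C the iodo aldehyde F2; an intramolecular Nozaki–Hiyama–Kishi reaction (CrCl2, catalytic NiCl2, DMF) the free allylic alcohol F3, with the same chair preference for an equatorial boronate; silylation (i-Pr3SiOTf, 2,6-lutidine) returns to the route at 20.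

Step 13. Rear-side attack at a neopentyl carbon is slow, so a single-electron pathway with loss of stereospecificity, or bromination of the alkene, may take over.

Step 15. The base may discriminate poorly between the two α-methylene groups, since reagent control on this spiro ketone is extrapolated from simple 4-substituted cyclohexanones; base-induced elimination at C4 is a lesser risk. Fallback: separation in place of reagent control. It sets out from 23: LiN(i-Pr)2/Me3SiCl would give 24 together with the regioisomeric silyl enol ether F4; bromination and bromide equilibration of the mixture as in step 16 give 26 and the C10 bromo ketone F5, which are diastereomers and are separated by chromatography; the route is rejoined at 26.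

Step 18. The ion pair may dissociate, so that chloride adds to a free tertiary cation from the axial face (C9 epimer), or proton loss to alkenes and ring contraction of the bromohydrin may compete. Fallback: inversion through a bridged ion in place of retention through an ion pair. It sets out from 26: MeMgBr with CeCl3 at −78 °C (equatorial attack) would give the C9-epimeric alcohol F6 with an axial hydroxyl; HCl under ionising conditions then removes the axial oxygen, the neighbouring bromine bridges the cation and chloride enters anti to it, returning to the route at 29.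

Step 9. Boryl–copper addition at a β-carbon flanked by two quaternary carbons may be slow, and face selectivity may be low. Fallback: the C–B stereocentre is made by lithiation–borylation. It sets out from 12: NaBH4 reduction would give the alcohol F7; carbamoylation (i-Pr2NCOCl) the carbamate F8; sparteine-mediated lithiation with s-BuLi, trapping with allyl pinacol boronate and 1,2-migration the homoallyl boronate F9; ozonolysis the silyl-capped ynal F10; Bu4NF buffered with acetic acid returns to the route at 18.

## Further compounds

F1 | step 12 | methyl (3S)-4-[8-(1-iodoethenyl)-1,4-dioxaspiro[4.5]decan-8-yl]-4-methyl-3-(4,4,5,5-tetramethyl-1,3,2-dioxaborolan-2-yl)pentanoate | C=C(I)C1(CCC2(CC1)OCCO2)C(C)(C)[C@H](CC(=O)OC)B1OC(C)(C)C(C)(C)O1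
F2 | step 12 | (3S)-4-[8-(1-iodoethenyl)-1,4-dioxaspiro[4.5]decan-8-yl]-4-methyl-3-(4,4,5,5-tetramethyl-1,3,2-dioxaborolan-2-yl)pentanal | C=C(I)C1(CCC2(CC1)OCCO2)C(C)(C)[C@H](CC=O)B1OC(C)(C)C(C)(C)O1
F3 | step 12 | (2R,4S)-2-hydroxy-5,5-dimethyl-1-methylidene-4-(4,4,5,5-tetramethyl-1,3,2-dioxaborolan-2-yl)spiro[5.5]undecan-9-one ethylene ketal | C=C1[C@H](O)C[C@H](B3OC(C)(C)C(C)(C)O3)C(C)(C)C12CCC4(CC2)OCCO4
F4 | step 15 | regioisomeric silyl enol ether (double bond C9=C10; C6 epimer of 24 in effect) | C=C1[C@H](O[Si](C(C)C)(C(C)C)C(C)C)C[C@@H](Br)C(C)(C)[C@]12CC=C(O[Si](C)(C)C)CC2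
F5 | step 15 | regioisomeric bromo ketone (equatorial bromide at C10) | C=C1[C@H](O[Si](C(C)C)(C(C)C)C(C)C)C[C@@H](Br)C(C)(C)[C@]12C[C@@H](Br)C(=O)CC2
F6 | step 18 | (2R,4R,6S,8S,9R)-4,8-dibromo-5,5,9-trimethyl-1-methylidene-2-(triisopropylsilyloxy)spiro[5.5]undecan-9-ol (hydroxyl axial and cis to the C8 bromide) | C=C1[C@H](O[Si](C(C)C)(C(C)C)C(C)C)C[C@@H](Br)C(C)(C)[C@]12CC[C@@](C)(O)[C@@H](Br)C2
F7 | step 9 | 2-methyl-2-{8-[(triisopropylsilyl)ethynyl]-1,4-dioxaspiro[4.5]decan-8-yl}propan-1-ol | OCC(C)(C)C1(C#C[Si](C(C)C)(C(C)C)C(C)C)CCC2(CC1)OCCO2
F8 | step 9 | 2-methyl-2-{8-[(triisopropylsilyl)ethynyl]-1,4-dioxaspiro[4.5]decan-8-yl}propyl N,N-diisopropylcarbamate | CC(C)N(C(C)C)C(=O)OCC(C)(C)C1(C#C[Si](C(C)C)(C(C)C)C(C)C)CCC2(CC1)OCCO2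
F9 | step 9 | (S)-homoallyl boronate: 2-{(3S)-2-methyl-2-{8-[(triisopropylsilyl)ethynyl]-1,4-dioxaspiro[4.5]decan-8-yl}hex-5-en-3-yl}-4,4,5,5-tetramethyl-1,3,2-dioxaborolane | C(#C[Si](C(C)C)(C(C)C)C(C)C)C1(CCC2(CC1)OCCO2)C(C)(C)[C@H](CC=C)B1OC(C)(C)C(C)(C)O1
F10 | step 9 | (3S)-4-methyl-3-(4,4,5,5-tetramethyl-1,3,2-dioxaborolan-2-yl)-4-{8-[(triisopropylsilyl)ethynyl]-1,4-dioxaspiro[4.5]decan-8-yl}pentanal | C(#C[Si](C(C)C)(C(C)C)C(C)C)C1(CCC2(CC1)OCCO2)C(C)(C)[C@H](CC=O)B1OC(C)(C)C(C)(C)O1
A1 | alternative 1 | (E)-configured monocyclic bromohydrin: (3R)-3-bromo-2-methyl-6-(4-methylcyclohex-3-en-1-ylidene)heptan-2-ol | C/C(CC[C@@H](Br)C(C)(C)O)=C1\CC=C(C)CC1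
A2 | alternative 1 | bromo spiro diene with exocyclic methylene | C=C1CC[C@@H](Br)C(C)(C)[C@]12CCC(C)=CC2
A3 | alternative 2 | vinyl bromide Heck precursor with tethered cyclohexene ketal | C=C(Br)[C@H](O[Si](C)(C)C(C)(C)C)C[C@@H](Br)C(C)(C)C1=CCC2(CC1)OCCO2
A4 | alternative 2 | spiro diene ketal with complete ring A | C=C1[C@H](O[Si](C)(C)C(C)(C)C)C[C@@H](Br)C(C)(C)[C@@]12C=CC3(CC2)OCCO3
A5 | alternative 3 | bromo cyclocitral: (5R)-5-bromo-2,6,6-trimethylcyclohex-1-ene-1-carbaldehyde | CC1=C(C=O)C(C)(C)[C@H](Br)CC1
A6 | alternative 3 | methyl vinyl ketone | C=CC(C)=O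
A7 | alternative 3 | bromo spiro cyclohexenone | C=C1CC[C@@H](Br)C(C)(C)[C@]12CCC(=O)C=C2
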